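**Plan**

1. Numbering: ring A is the resorcinol ring (C1' acyl, O-2', C3', O-4'), ring B the chalcone phenol ring; the C5 chain is C1'' (benzylic CH2), C2''=C3'' (methyl on C3''), C4'' (CH2O).
2. Retrosynthesis: first the four O–CH2OMe protecting bonds, then C3'–C1'' (Suzuki–Miyaura allyl–aryl coupling of the C3' boronate of the complete chalcone with the C1'' methyl carbonate of the complete C5 coumarate), then the chalcone Cα=Cβ bond (Claisen–Schmidt), the ester C(=O)–O bond at C4'' (Steglich), the coumarate Cα=Cβ bond (Doebner) and the C4''–O bond (allylic oxidation of a prenyl carbonate).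
3. Enabling feature: C3' lies between O-2' and O-4' of ring A, so iodination of 2,4-dihydroxyacetophenone marks exactly this carbon and iodine is later exchanged for boron; C1'' is a primary allylic carbon, so its carbonate ionises to an η3-allyl palladium unit over C1''–C3'' while the less reactive cinnamate at C4'' stays.
4. Forward order: fragment 1 (prenol → carbonate → E alcohol → coumarate ester) and fragment 2 (acetophenone → iodide → bis-acetal → chalcone → boronate) are made separately, joined in step 10 and deprotected in step 11; no ring is built, the three benzene rings are bought.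
5. Stereochemistry: there is no stereocentre; E at C2''=C3'' comes from the trans-methyl preference of the SeO2 oxidation and is carried through the syn η3-allyl complex; E of both arylpropenoyl units comes from thermodynamic control in the Doebner and Claisen–Schmidt condensations.
6. Helpers: iodine and boron at C3' and the carbonate at C1'' are used up in the key step; the four methoxymethyl groups leave in the last step.

Key step: step 10

**Route**

Step 1
Reactants: 1 4-hydroxybenzaldehyde
Product: 2 4-(methoxymethoxy)benzaldehyde
Conditions: MOMCl, i-Pr2NEt, CH2Cl2, 0 °C to rt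
Reagents that add atoms: chloromethyl methyl ether, COCCl
Why: Williamson-type O-alkylation of the phenol by the reactive α-chloro ether gives the methoxymethyl acetal, which masks the acidic phenol for the later base-mediated condensations.

Step 2
Reactants: 2 4-(methoxymethoxy)benzaldehyde
Product: 4 (E)-3-[4-(methoxymethoxy)phenyl]prop-2-enoic acid, via arylidenemalonic acid 3 (not isolated)
Conditions: malonic acid, pyridine, piperidine (cat.), 90 °C
Reagents that add atoms: malonic acid, O=C(O)CC(=O)O
Why: Knoevenagel–Doebner condensation followed by decarboxylation in hot pyridine should deliver the thermodynamically favoured E cinnamic acid while the acetal survives the basic medium.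

Step 3
Reactants: 5 3-methylbut-2-en-1-ol (prenol)
Product: 6 methyl 3-methylbut-2-en-1-yl carbonate
Conditions: ClCO2Me, pyridine, CH2Cl2, 0 °C
Reagents that add atoms: methyl chloroformate, COC(=O)Cl
Why: Acylation of the primary allylic alcohol by the chloroformate under pyridine catalysis installs the carbonate that later serves as the leaving group for palladium.

Step 4
Reactants: 6 methyl 3-methylbut-2-en-1-yl carbonate
Product: 7 (E)-4-hydroxy-3-methylbut-2-en-1-yl methyl carbonate
Conditions: SeO2 (0.3 equiv), t-BuOOH (70 % in water, 3 equiv), salicylic acid (cat.), CH2Cl2, rt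
Reagents that add atoms: selenium dioxide, O=[Se]=O (transfers the oxygen atom); tert-butyl hydroperoxide, CC(C)(C)OO (terminal source of that oxygen)
Why: Riley-type allylic oxidation (ene reaction then [2,3]-sigmatropic shift at selenium) attacks the more substituted alkene terminus at the methyl group trans to the CH2O substituent, which should fix the E geometry of the trisubstituted alkene.

Step 5
Reactants: 7 (E)-4-hydroxy-3-methylbut-2-en-1-yl methyl carbonate; 4 (E)-3-[4-(methoxymethoxy)phenyl]prop-2-enoic acid
Product: 8 (E)-4-[(methoxycarbonyl)oxy]-2-methylbut-2-en-1-yl (E)-3-[4-(methoxymethoxy)phenyl]prop-2-enoate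
Conditions: DCC, DMAP (cat.), CH2Cl2, 0 °C to rt
Reagents that add atoms: none
Why: Steglich esterification (carbodiimide activation of the acid and acyl transfer by DMAP) should acylate the primary allylic alcohol without touching the carbonate or either alkene.

Step 6
Reactants: 9 1-(2,4-dihydroxyphenyl)ethan-1-one (2,4-dihydroxyacetophenone)
Product: 10 1-(2,4-dihydroxy-3-iodophenyl)ethan-1-one
Conditions: I2 (0.4 equiv), HIO3 (0.2 equiv), EtOH/H2O, rt
Reagents that add atoms: iodine, [I][I]; iodic acid, O=I(=O)O
Why: Electrophilic aromatic iodination by iodine activated with iodic acid should go to C3, the carbon ortho to both hydroxyl groups (as in the 2-iodination of resorcinol), and the substoichiometric charge guards against a second iodination.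

Step 7
Reactants: 10 1-(2,4-dihydroxy-3-iodophenyl)ethan-1-one
Product: 11 1-[3-iodo-2,4-bis(methoxymethoxy)phenyl]ethan-1-one
Conditions: NaH, MOMCl, DMF, 0 °C to rt
Reagents that add atoms: chloromethyl methyl ether, COCCl
Why: Double Williamson alkylation of the bis-phenoxide, for which the strong base is needed to open the hydrogen bond of the chelated 2-hydroxyl group, masks both phenols that flank the iodine.

Step 8
Reactants: 11 1-[3-iodo-2,4-bis(methoxymethoxy)phenyl]ethan-1-one; 2 4-(methoxymethoxy)benzaldehyde
Product: 13 (E)-1-[3-iodo-2,4-bis(methoxymethoxy)phenyl]-3-[4-(methoxymethoxy)phenyl]prop-2-en-1-one, via β-hydroxy ketone aldol adduct 12 (not isolated)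
Conditions: KOH, EtOH/H2O, rt
Reagents that add atoms: none
Why: Claisen–Schmidt condensation of the methyl ketone enolate with the non-enolisable aldehyde and E1cB dehydration should give the E enone under thermodynamic control, the aryl iodide and the acetals being inert to hydroxide at room temperature.

Step 9
Reactants: 13 (E)-1-[3-iodo-2,4-bis(methoxymethoxy)phenyl]-3-[4-(methoxymethoxy)phenyl]prop-2-en-1-one
Product: 14 (E)-1-[2,4-bis(methoxymethoxy)-3-(4,4,5,5-tetramethyl-1,3,2-dioxaborolan-2-yl)phenyl]-3-[4-(methoxymethoxy)phenyl]prop-2-en-1-one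
Conditions: B2pin2, Pd(OAc)2 (4 mol %), SPhos (8 mol %), KOAc, 1,4-dioxane, 80 °C
Reagents that add atoms: bis(pinacolato)diboron, CC1(C)OB(B2OC(C)(C)C(C)(C)O2)OC1(C)C
Why: Miyaura borylation (oxidative addition of the aryl iodide, acetate-assisted transmetalation from the diboron, reductive elimination) exchanges iodine for boron at C3', the bulky electron-rich biarylphosphine being chosen because both ortho positions are substituted.

Step 10
Reactants: 14 (E)-1-[2,4-bis(methoxymethoxy)-3-(4,4,5,5-tetramethyl-1,3,2-dioxaborolan-2-yl)phenyl]-3-[4-(methoxymethoxy)phenyl]prop-2-en-1-one; 8 (E)-4-[(methoxycarbonyl)oxy]-2-methylbut-2-en-1-yl (E)-3-[4-(methoxymethoxy)phenyl]prop-2-enoate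
Product: 15 (E)-4-{2,6-bis(methoxymethoxy)-3-[(E)-3-[4-(methoxymethoxy)phenyl]prop-2-enoyl]phenyl}-2-methylbut-2-en-1-yl (E)-3-[4-(methoxymethoxy)phenyl]prop-2-enoate
Conditions: Pd2(dba)3 (2.5 mol %), SPhos (10 mol %), THF, 45 °C, no added base
Reagents that add atoms: none
Why: Zerovalent palladium ionises the primary allylic methyl carbonate of 8 with inversion to an η3-allyl palladium complex in which the acyloxymethyl group sits syn and the methyl group anti, loss of CO2 leaves a palladium methoxide that activates the boronate 14, the aryl group moves from boron to palladium, and reductive elimination joins C3' of ring A to the unsubstituted CH2 terminus. The closest known reaction type is the Suzuki–Miyaura allyl–aryl coupling of arylboron compounds with allylic carbonates, a Tsuji–Trost ionisation followed by transmetalation that needs no added base. No ring is closed and no stereocentre is formed; the element at stake is the E geometry of C2''=C3'', which is set in step 4 and should be carried through because syn/anti exchange would need a σ-allyl complex at the fully substituted C3''. Site selectivity on ring A is fixed by the boron atom that stands where iodine was placed between O-2' and O-4', and the choice between the allyl termini is secured by the doubly ortho-substituted aryl group, which cannot reach the fully substituted end. Chemoselectivity between the two allylic esters of 8 rests on the carbonate, which ionises irreversibly at 45 °C while the cinnamate at C4'' should not, and the neutral medium leaves both enones, the ester and the four acetals untouched.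

Step 11
Reactants: 15 (E)-4-{2,6-bis(methoxymethoxy)-3-[(E)-3-[4-(methoxymethoxy)phenyl]prop-2-enoyl]phenyl}-2-methylbut-2-en-1-yl (E)-3-[4-(methoxymethoxy)phenyl]prop-2-enoate
Product: 16 isogemichalcone B, (E)-4-{2,6-dihydroxy-3-[(E)-3-(4-hydroxyphenyl)prop-2-enoyl]phenyl}-2-methylbut-2-en-1-yl (E)-3-(4-hydroxyphenyl)prop-2-enoate
Conditions: 3 M aq. HCl, THF, 40 °C
Reagents that add atoms: none
Why: Acid-catalysed hydrolysis of the four aryl methoxymethyl acetals through oxocarbenium ions frees the phenols, and the absence of an alcohol solvent together with the low temperature should spare the allylic cinnamate ester and both enones.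

**Compound list**

1 | 4-hydroxybenzaldehyde | O=Cc1ccc(O)cc1 | starting material
2 | 4-(methoxymethoxy)benzaldehyde | COCOc1ccc(C=O)cc1 | intermediate
3 | 2-[4-(methoxymethoxy)benzylidene]malonic acid (not isolated) | COCOc1ccc(C=C(C(=O)O)C(=O)O)cc1 | intermediate
4 | (E)-3-[4-(methoxymethoxy)phenyl]prop-2-enoic acid | COCOc1ccc(/C=C/C(=O)O)cc1 | intermediate
5 | 3-methylbut-2-en-1-ol (prenol) | CC(C)=CCO | starting material
6 | methyl 3-methylbut-2-en-1-yl carbonate | COC(=O)OCC=C(C)C | intermediate
7 | (E)-4-hydroxy-3-methylbut-2-en-1-yl methyl carbonate | COC(=O)OC/C=C(\C)CO | intermediate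
8 | (E)-4-[(methoxycarbonyl)oxy]-2-methylbut-2-en-1-yl (E)-3-[4-(methoxymethoxy)phenyl]prop-2-enoate | COC(=O)OC/C=C(\C)COC(=O)/C=C/c1ccc(OCOC)cc1 | intermediate
9 | 1-(2,4-dihydroxyphenyl)ethan-1-one | CC(=O)c1ccc(O)cc1O | starting material
10 | 1-(2,4-dihydroxy-3-iodophenyl)ethan-1-one | CC(=O)c1ccc(O)c(I)c1O | intermediate
11 | 1-[3-iodo-2,4-bis(methoxymethoxy)phenyl]ethan-1-one | CC(=O)c1ccc(OCOC)c(I)c1OCOC | intermediate
12 | 3-hydroxy-1-[3-iodo-2,4-bis(methoxymethoxy)phenyl]-3-[4-(methoxymethoxy)phenyl]propan-1-one (racemic, not isolated) | COCOc1ccc(C(O)CC(=O)c2ccc(OCOC)c(I)c2OCOC)cc1 | intermediate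
13 | (E)-1-[3-iodo-2,4-bis(methoxymethoxy)phenyl]-3-[4-(methoxymethoxy)phenyl]prop-2-en-1-one | COCOc1ccc(/C=C/C(=O)c2ccc(OCOC)c(I)c2OCOC)cc1 | intermediate
14 | (E)-1-[2,4-bis(methoxymethoxy)-3-(4,4,5,5-tetramethyl-1,3,2-dioxaborolan-2-yl)phenyl]-3-[4-(methoxymethoxy)phenyl]prop-2-en-1-one | COCOc1ccc(/C=C/C(=O)c2ccc(OCOC)c(B3OC(C)(C)C(C)(C)O3)c2OCOC)cc1 | intermediate
15 | (E)-4-{2,6-bis(methoxymethoxy)-3-[(E)-3-[4-(methoxymethoxy)phenyl]prop-2-enoyl]phenyl}-2-methylbut-2-en-1-yl (E)-3-[4-(methoxymethoxy)phenyl]prop-2-enoate | C/C(=C\Cc1c(OCOC)ccc(C(=O)/C=C/c2ccc(OCOC)cc2)c1OCOC)COC(=O)/C=C/c1ccc(OCOC)cc1 | intermediate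
16 | isogemichalcone B, (E)-4-{2,6-dihydroxy-3-[(E)-3-(4-hydroxyphenyl)prop-2-enoyl]phenyl}-2-methylbut-2-en-1-yl (E)-3-(4-hydroxyphenyl)prop-2-enoate | C/C(=C\Cc1c(O)ccc(C(=O)/C=C/c2ccc(O)cc2)c1O)COC(=O)/C=C/c1ccc(O)cc1 | target

**Count and risks**

Total step count: 11. Longest linear sequence: 6 steps (steps 6 to 11).

Steps most likely to fail:

Step 10. The doubly ortho-substituted boronate may transmetalate slowly, so that protodeboronation, capture of the allyl complex by methoxide, a second ionisation of the allylic cinnamate in the product, or partial syn/anti exchange with loss of alkene geometry could compete. The fallback sets out from 13 and comes back at 15; it brings in the C5 unit without the ester and oxidises it late. Suzuki–Miyaura coupling of 13 with commercial 3-methylbut-2-enylboronic acid pinacol ester (PdCl2(dppf), K3PO4, THF/H2O, 65 °C) should give (E)-1-[2,4-bis(methoxymethoxy)-3-(3-methylbut-2-en-1-yl)phenyl]-3-[4-(methoxymethoxy)phenyl]prop-2-en-1-one F1. Riley-type oxidation of its trans methyl group (SeO2 cat., t-BuOOH, CH2Cl2, rt) should give (E)-1-{3-[(E)-4-hydroxy-3-methylbut-2-en-1-yl]-2,4-bis(methoxymethoxy)phenyl}-3-[4-(methoxymethoxy)phenyl]prop-2-en-1-one F2. Steglich esterification of F2 with acid 4 (DCC, DMAP, CH2Cl2) returns to 15.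

Step 9. Oxidative addition and boron transfer at the hindered, electron-rich C3' may be slow, so that reduction of the C–I bond or conjugate borylation of the enone could take over. The fallback sets out from 8 and 13 and comes back at 15; it reverses the polarity of the partners. Borylation of the carbonate 8 (B2pin2, Pd2(dba)3, THF, 50 °C) should give (E)-2-methyl-4-(4,4,5,5-tetramethyl-1,3,2-dioxaborolan-2-yl)but-2-en-1-yl (E)-3-[4-(methoxymethoxy)phenyl]prop-2-enoate F3. This is coupled with the iodide 13 in a Suzuki–Miyaura reaction (Pd(OAc)2, SPhos, aq. K3PO4, THF, 40 °C) with bond formation at the CH2 terminus; the alkene geometry of the product would have to be checked, because boron-to-palladium transfer passes through a σ-allyl complex at C3''.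

Step 11. Acid may promote solvolysis or ionisation of the allylic ester, attack of a freed ortho phenol on the allylic system, or closure of the 2'-hydroxychalcone to a flavanone before all four acetals are gone. The fallback sets out from 7 and 14 and comes back at 16; it removes the acid-labile groups before the ester exists. Silylation of 7 (TBSCl, imidazole, DMF) should give (E)-4-[(tert-butyldimethylsilyl)oxy]-3-methylbut-2-en-1-yl methyl carbonate F4. Coupling of F4 with 14 under the conditions of step 10 should give (E)-1-{3-[(E)-4-[(tert-butyldimethylsilyl)oxy]-3-methylbut-2-en-1-yl]-2,4-bis(methoxymethoxy)phenyl}-3-[4-(methoxymethoxy)phenyl]prop-2-en-1-one F5. Aqueous HCl in THF then removes the three acetals and the silyl group to give (E)-1-{2,4-dihydroxy-3-[(E)-4-hydroxy-3-methylbut-2-en-1-yl]phenyl}-3-(4-hydroxyphenyl)prop-2-en-1-one F6. Mitsunobu esterification of the primary allylic alcohol of F6 with commercial (E)-4-hydroxycinnamic acid (PPh3, DIAD, THF, 0 °C), in which the carboxylic acid as the most acidic pronucleophile is expected to be alkylated in preference to the phenols, ends at 16.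

**Further compounds**

F1 | step 10 | (E)-1-[2,4-bis(methoxymethoxy)-3-(3-methylbut-2-en-1-yl)phenyl]-3-[4-(methoxymethoxy)phenyl]prop-2-en-1-one | CC(C)=CCc1c(OCOC)ccc(C(=O)/C=C/c2ccc(OCOC)cc2)c1OCOC
F2 | step 10 | (E)-1-{3-[(E)-4-hydroxy-3-methylbut-2-en-1-yl]-2,4-bis(methoxymethoxy)phenyl}-3-[4-(methoxymethoxy)phenyl]prop-2-en-1-one | C/C(=C\Cc1c(OCOC)ccc(C(=O)/C=C/c2ccc(OCOC)cc2)c1OCOC)CO
F3 | step 9 | (E)-2-methyl-4-(4,4,5,5-tetramethyl-1,3,2-dioxaborolan-2-yl)but-2-en-1-yl (E)-3-[4-(methoxymethoxy)phenyl]prop-2-enoate | C/C(=C\CB1OC(C)(C)C(C)(C)O1)COC(=O)/C=C/c1ccc(OCOC)cc1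
F4 | step 11 | (E)-4-[(tert-butyldimethylsilyl)oxy]-3-methylbut-2-en-1-yl methyl carbonate | COC(=O)OC/C=C(\C)CO[Si](C)(C)C(C)(C)C
F5 | step 11 | (E)-1-{3-[(E)-4-[(tert-butyldimethylsilyl)oxy]-3-methylbut-2-en-1-yl]-2,4-bis(methoxymethoxy)phenyl}-3-[4-(methoxymethoxy)phenyl]prop-2-en-1-one | C/C(=C\Cc1c(OCOC)ccc(C(=O)/C=C/c2ccc(OCOC)cc2)c1OCOC)CO[Si](C)(C)C(C)(C)C
F6 | step 11 | (E)-1-{2,4-dihydroxy-3-[(E)-4-hydroxy-3-methylbut-2-en-1-yl]phenyl}-3-(4-hydroxyphenyl)prop-2-en-1-one | C/C(=C\Cc1c(O)ccc(C(=O)/C=C/c2ccc(O)cc2)c1O)CO
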